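## Retrosynthetic overview

1. The C40 chain is cut twice by Wittig olefination, at C11'=C12' and then at C11=C12 (carotenoid numbering), into an acetylenic C15 phosphonium salt, the C10 dialdehyde and a trihydroxy C15 phosphonium salt.
2. The trihydroxy C15 salt goes back through a vinyl carbinol and a C13 enone (Wittig at C7) to a bicyclic lactol, and this to a 2-oxabicyclo[2.2.2]octan-3-one in which C7 is a lactone carbonyl bound to O3.
3. Key disconnection: the ring bond C1–C6 of the cyclohexanetriol (gem-dimethyl carbon to the carbinol carbon that carries the polyene), made by an iron-hydride hydrogen-atom-transfer (MHAT) radical cyclisation of a monocyclic α-keto-δ-lactone. Enabling feature: the C7 branch on C6 and the oxygen on C3 sit 1,4-cis on the six-membered ring, so they can be joined in a temporary lactone that turns C6 into an activated ketone and fixes the face of attack, while C1 with its two methyls is exactly the tertiary radical of a methallyl group.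
4. The α-keto lactone comes from (S)-epichlorohydrin plus isopropenyl Grignard reagent (C1–C4, both ring methyls) and the hydrazone of ethyl 2-oxobutanoate (C5–C7 and the 5-methyl); the 5-OH is put in by enolate hydroxylation.
5. Ring order: temporary δ-lactone (step 3), then the cyclohexane by C1–C6 closure (step 5), then the lactone is opened (steps 6 and 7); the cyclohexene ring of the acetylenic end is bought as (4R,6R)-actinol.

Key step: step 5

Remark: read from the SMILES, the triol end is (3S,5S,6S), with 3-OH and 5-OH cis, 6-OH trans to both and the side chain cis to 3-OH, and the other end is (3'R). (4R,6R)-Actinol, (E)-3-methylpent-2-en-4-yn-1-ol and the C10 dialdehyde are taken as purchasable.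

## Route

Step 1
Reactants: 1 (S)-epichlorohydrin
Product: 3 (S)-2-(2-methylprop-2-en-1-yl)oxirane, via chlorohydrin 2 (not isolated)
Conditions: CH2=C(CH3)MgBr, CuI (10 mol%), THF, −40 °C; then NaOH, Et2O/H2O, rt; distillation
Reagents that add atoms: isopropenylmagnesium bromide, C=C(C)[Mg]Br
Why: Copper-catalysed Grignard opening of the epoxide at its CH2 terminus followed by base-induced ring closure with loss of chloride (intramolecular Williamson reaction) moves the epoxide along the chain without touching the stereocentre, which is taken over from 1 and becomes C3 of the target.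

Step 2
Reactants: 4 ethyl 2-oxobutanoate
Product: 5 ethyl 2-(2,2-dimethylhydrazinylidene)butanoate
Conditions: Me2NNH2, AcOH (cat.), EtOH, rt
Reagents that add atoms: 1,1-dimethylhydrazine, CN(C)N
Why: Hydrazone formation (condensation) masks the ketone and makes C3 of the keto ester a clean azaenolate donor for the next step; no stereocentre is formed.

Step 3
Reactants: 3 (S)-2-(2-methylprop-2-en-1-yl)oxirane; 5 ethyl 2-(2,2-dimethylhydrazinylidene)butanoate
Product: 7 (6S)-3-hydroxy-4-methyl-6-(2-methylprop-2-en-1-yl)-5,6-dihydro-2H-pyran-2-one, via hydroxy hydrazone ester 6 (not isolated)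
Conditions: LiN(i-Pr)2, THF, −78 °C; 3, −78 → 0 °C; then sat. aq. oxalic acid/Et2O, rt
Reagents that add atoms: water, O
Why: Azaenolate alkylation of the dimethylhydrazone with the terminal epoxide (SN2 at CH2), lactonisation of the alkoxide onto the ethyl ester and hydrazone hydrolysis should give the α-keto-δ-lactone, which rests as its enol, so the centre made in the alkylation is erased and only the epoxide-derived centre remains.

Step 4
Reactants: 7 (6S)-3-hydroxy-4-methyl-6-(2-methylprop-2-en-1-yl)-5,6-dihydro-2H-pyran-2-one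
Product: 8 (4S,6S)-4-hydroxy-4-methyl-6-(2-methylprop-2-en-1-yl)oxane-2,3-dione
Conditions: KN(SiMe3)2, THF, −78 °C; 3-phenyl-2-(phenylsulfonyl)oxaziridine, −78 °C; AcOH quench at −78 °C
Reagents that add atoms: 3-phenyl-2-(phenylsulfonyl)oxaziridine, O=S(=O)(c1ccccc1)N1OC1c1ccccc1
Why: Davis hydroxylation of the potassium enolate puts oxygen on the methyl-bearing enolate carbon; the oxidant should approach the sofa-shaped ring anti to the pseudo-equatorial side chain at C6 (the facial preference known for additions to 6-substituted 5,6-dihydropyran-2-ones), which sets the tertiary carbinol with OH trans and CH3 cis to the methallyl group, and the cold acidic quench avoids α-ketol rearrangement.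

Step 5
Reactants: 8 (4S,6S)-4-hydroxy-4-methyl-6-(2-methylprop-2-en-1-yl)oxane-2,3-dione
Product: 9 (1S,4S,5S)-4,5-dihydroxy-5,8,8-trimethyl-2-oxabicyclo[2.2.2]octan-3-one
Conditions: Fe(acac)3 (30 mol%), PhSiH2(Oi-Pr) (2.5 equiv), THF/i-PrOH 9:1, high dilution, 40 °C, Ar; aqueous work-up (pH 7)
Reagents that add atoms: none
Why: The iron hydride formed from Fe(acac)3 and the silane transfers a hydrogen atom to the CH2 terminus of the 1,1-disubstituted alkene (Markovnikov MHAT), and the nucleophilic tertiary radical at the gem-dimethyl carbon adds to the ketone carbon of the 1,2-dicarbonyl; the alkoxy radical is reduced at once by divalent iron to the trivalent iron alkoxide, which makes the reversible addition productive. The closest known reaction type is the iron-mediated HAT radical cyclisation of alkene-tethered ketones to tertiary cycloalkanols. The cyclohexane is closed in 6-exo-trig mode onto C=O, transannularly across the lactone, whose planar O–C(=O)–C(=O) unit makes the required boat easy to reach, and the product is a 2-oxabicyclo[2.2.2]octan-3-one. The new stereocentre (the carbinol carbon, C6 of the target) is fixed by the tether alone: the radical-bearing chain hangs from the C–O carbon of the lactone and can reach only the ketone face on its own side, so the lactone carbonyl (future C7) ends cis to the ring oxygen (future 3-OH) and the new OH trans to the existing tertiary OH, while the two existing centres are not touched. The step needs chemoselectivity (ketone C=O against lactone C=O, against hydrosilylation of the keto group and against β-scission of the alkoxy radical); it rests on the much higher radical affinity of the keto carbonyl, the mild silane and chelation of the α-hydroxy-1,2-dicarbonyl unit to iron, which places the reductant at the oxygen where the radical develops.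

Step 6
Reactants: 9 (1S,4S,5S)-4,5-dihydroxy-5,8,8-trimethyl-2-oxabicyclo[2.2.2]octan-3-one
Product: 10 (1S,4S,5S)-5,8,8-trimethyl-2-oxabicyclo[2.2.2]octane-3,4,5-triol (lactol, both anomers)
Conditions: i-Bu2AlH (3.5 equiv), CH2Cl2, −78 °C; aq. Rochelle salt
Reagents that add atoms: none
Why: Partial reduction of the lactone to the lactol with i-Bu2AlH stops at the tetrahedral aluminate at low temperature, the two tertiary hydroxyls only consuming hydride, and the anomeric centre is of no consequence.

Step 7
Reactants: 10 (1S,4S,5S)-5,8,8-trimethyl-2-oxabicyclo[2.2.2]octane-3,4,5-triol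
Product: 11 (3E)-4-[(1S,2S,4S)-1,2,4-trihydroxy-2,6,6-trimethylcyclohexyl]but-3-en-2-one
Conditions: Ph3P=CHC(O)CH3 (3 equiv), PhCO2H (cat.), toluene, 80 °C
Reagents that add atoms: 1-(triphenylphosphoranylidene)propan-2-one, CC(=O)C=P(c1ccccc1)(c1ccccc1)c1ccccc1
Why: Wittig olefination with a stabilised ylide under neutral conditions takes the open hydroxy-aldehyde form of the strained bicyclic lactol, gives the E-enone (C7=C8) and at the same time frees the 3-OH, so the temporary ring is gone.

Step 8
Reactants: 11 (3E)-4-[(1S,2S,4S)-1,2,4-trihydroxy-2,6,6-trimethylcyclohexyl]but-3-en-2-one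
Product: 12 (1S,2S,4S)-1-[(1E)-3-hydroxy-3-methylpenta-1,4-dien-1-yl]-2,6,6-trimethylcyclohexane-1,2,4-triol (both epimers at the new carbinol)
Conditions: CH2=CHMgBr (6 equiv), THF, −30 → 0 °C; H2O
Reagents that add atoms: vinylmagnesium bromide, C=C[Mg]Br
Why: Grignard 1,2-addition to the ionone-type enone (excess reagent covers the three hydroxyls) gives the doubly allylic tertiary alcohol, whose new centre is lost in the next step.

Step 9
Reactants: 12 (1S,2S,4S)-1-[(1E)-3-hydroxy-3-methylpenta-1,4-dien-1-yl]-2,6,6-trimethylcyclohexane-1,2,4-triol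
Product: 13 [(2E,4E)-3-methyl-5-[(1S,2S,4S)-1,2,4-trihydroxy-2,6,6-trimethylcyclohexyl]penta-2,4-dien-1-yl]triphenylphosphonium bromide
Conditions: PPh3·HBr (1.05 equiv), MeOH/CH2Cl2, 0 °C → rt
Reagents that add atoms: triphenylphosphine hydrobromide, [Br-].[PH+](c1ccccc1)(c1ccccc1)c1ccccc1
Why: Ionisation of the doubly allylic tertiary alcohol and capture of the pentadienyl cation by PPh3 at its unhindered terminus (allylic transposition, the classical route from vinyl carbinols to C15 Wittig salts) should give the salt with the thermodynamic E geometry at C9=C10, the acid being used up as it reacts.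

Step 10
Reactants: 14 (4R,6R)-4-hydroxy-2,2,6-trimethylcyclohexan-1-one (actinol)
Product: 15 (4R,6R)-2,2,6-trimethyl-4-[(triethylsilyl)oxy]cyclohexan-1-one
Conditions: Et3SiCl, imidazole, DMF, 0 °C → rt
Reagents that add atoms: chlorotriethylsilane, CC[Si](Cl)(CC)CC
Why: Silylation of the secondary alcohol protects it against the strong base of the next step; the (R)-carbinol centre, the future C3', is bought with 14.

Step 11
Reactants: 15 (4R,6R)-2,2,6-trimethyl-4-[(triethylsilyl)oxy]cyclohexan-1-one
Product: 16 (4R)-2,6,6-trimethyl-4-[(triethylsilyl)oxy]cyclohex-1-en-1-yl trifluoromethanesulfonate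
Conditions: LiN(i-Pr)2, THF, −78 → 0 °C; PhNTf2, −78 °C → rt; H2O
Reagents that add atoms: N-phenylbis(trifluoromethanesulfonimide), O=S(=O)(N(c1ccccc1)S(=O)(=O)C(F)(F)F)C(F)(F)F
Why: Deprotonation at the only α-CH and O-triflation of the enolate give the tetrasubstituted enol triflate, which erases the methyl-bearing centre on purpose and leaves the carbinol centre untouched.

Step 12
Reactants: 16 (4R)-2,6,6-trimethyl-4-[(triethylsilyl)oxy]cyclohex-1-en-1-yl trifluoromethanesulfonate; 17 (E)-3-methylpent-2-en-4-yn-1-ol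
Product: 18 (2E)-3-methyl-5-[(4R)-2,6,6-trimethyl-4-[(triethylsilyl)oxy]cyclohex-1-en-1-yl]pent-2-en-4-yn-1-ol
Conditions: Pd(PPh3)4 (5 mol%), CuI (10 mol%), Et3N, DMF, rt → 40 °C
Reagents that add atoms: none
Why: Sonogashira coupling of the vinyl triflate with the terminal alkyne builds the ring–C7'≡C8' unit and keeps the E geometry of the enynol.

Step 13
Reactants: 18 (2E)-3-methyl-5-[(4R)-2,6,6-trimethyl-4-[(triethylsilyl)oxy]cyclohex-1-en-1-yl]pent-2-en-4-yn-1-ol
Product: 19 [(2E)-5-[(4R)-4-hydroxy-2,6,6-trimethylcyclohex-1-en-1-yl]-3-methylpent-2-en-4-yn-1-yl]triphenylphosphonium bromide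
Conditions: PPh3·HBr, MeOH, rt
Reagents that add atoms: triphenylphosphine hydrobromide, [Br-].[PH+](c1ccccc1)(c1ccccc1)c1ccccc1
Why: The primary allylic alcohol is converted into the phosphonium salt by PPh3·HBr (allylic substitution), and the acidic methanol removes the triethylsilyl ether in the same operation.

Step 14
Reactants: 19 [(2E)-5-[(4R)-4-hydroxy-2,6,6-trimethylcyclohex-1-en-1-yl]-3-methylpent-2-en-4-yn-1-yl]triphenylphosphonium bromide; 20 (2E,4E,6E)-2,7-dimethylocta-2,4,6-trienedial
Product: 22 (2E,4E,6E,8E,10E)-13-[(4R)-4-hydroxy-2,6,6-trimethylcyclohex-1-en-1-yl]-2,7,11-trimethyltrideca-2,4,6,8,10-pentaen-12-ynal, via (8Z)-aldehyde 21 (not isolated)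
Conditions: 20 (3 equiv), NaOMe, MeOH/CH2Cl2, 0 °C → rt, slow addition of 19; then heptane/EtOAc, reflux, dark
Reagents that add atoms: none
Why: Wittig mono-olefination of the symmetrical dialdehyde (kept in excess) forms C11'=C12', and heating should turn the Z part of the semi-stabilised ylide product into the E isomer.

Step 15
Reactants: 13 [(2E,4E)-3-methyl-5-[(1S,2S,4S)-1,2,4-trihydroxy-2,6,6-trimethylcyclohexyl]penta-2,4-dien-1-yl]triphenylphosphonium bromide; 22 (2E,4E,6E,8E,10E)-13-[(4R)-4-hydroxy-2,6,6-trimethylcyclohex-1-en-1-yl]-2,7,11-trimethyltrideca-2,4,6,8,10-pentaen-12-ynal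
Product: 24 all-E (3S,5S,6S,3'R)-7',8'-didehydro-5,6-dihydro-β,β-carotene-3,5,6,3'-tetrol, via (11Z)-isomer 23 (not isolated)
Conditions: NaOMe, MeOH/CH2Cl2, rt, dark; then heptane/EtOAc, reflux under N2, crystallisation
Reagents that add atoms: none
Why: Wittig olefination of the C25 aldehyde with the ylide of the unprotected trihydroxy salt forms C11=C12 and completes the C40 chain, thermal Z-to-E equilibration and crystallisation should deliver the all-E polyene, and no stereocentre is formed or touched.

## Compound list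

1 | (S)-epichlorohydrin | ClC[C@@H]1CO1 | starting material
2 | (S)-1-chloro-4-methylpent-4-en-2-ol | ClC[C@@H](O)CC(C)=C | intermediate (not isolated)
3 | (S)-2-(2-methylprop-2-en-1-yl)oxirane | C=C(C)C[C@H]1CO1 | intermediate
4 | ethyl 2-oxobutanoate | CCC(=O)C(=O)OCC | starting material
5 | ethyl 2-(2,2-dimethylhydrazinylidene)butanoate | CCOC(=O)C(CC)=NN(C)C | intermediate
6 | ethyl (5R)-2-(2,2-dimethylhydrazinylidene)-5-hydroxy-3,7-dimethyloct-7-enoate (both C3 epimers) | CCOC(=O)C(=NN(C)C)C(C)C[C@@H](O)CC(C)=C | intermediate (not isolated)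
7 | (6S)-3-hydroxy-4-methyl-6-(2-methylprop-2-en-1-yl)-5,6-dihydro-2H-pyran-2-one | O=C1O[C@@H](CC(C)=C)CC(C)=C1O | intermediate
8 | (4S,6S)-4-hydroxy-4-methyl-6-(2-methylprop-2-en-1-yl)oxane-2,3-dione | O=C1O[C@@H](CC(C)=C)C[C@](C)(O)C1=O | intermediate
9 | (1S,4S,5S)-4,5-dihydroxy-5,8,8-trimethyl-2-oxabicyclo[2.2.2]octan-3-one | O=C1[C@]2(O)C(C)(C)C[C@H](O1)C[C@]2(C)O | intermediate
10 | (1S,4S,5S)-5,8,8-trimethyl-2-oxabicyclo[2.2.2]octane-3,4,5-triol (both anomers) | OC1[C@]2(O)C(C)(C)C[C@H](O1)C[C@]2(C)O | intermediate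
11 | (3E)-4-[(1S,2S,4S)-1,2,4-trihydroxy-2,6,6-trimethylcyclohexyl]but-3-en-2-one | CC(=O)/C=C/[C@]1(O)C(C)(C)C[C@H](O)C[C@]1(C)O | intermediate
12 | (1S,2S,4S)-1-[(1E)-3-hydroxy-3-methylpenta-1,4-dien-1-yl]-2,6,6-trimethylcyclohexane-1,2,4-triol (both epimers at the side-chain carbinol) | C=CC(C)(O)/C=C/[C@]1(O)C(C)(C)C[C@H](O)C[C@]1(C)O | intermediate
13 | [(2E,4E)-3-methyl-5-[(1S,2S,4S)-1,2,4-trihydroxy-2,6,6-trimethylcyclohexyl]penta-2,4-dien-1-yl]triphenylphosphonium bromide | [Br-].c1ccccc1[P+](c1ccccc1)(c1ccccc1)C/C=C(C)/C=C/[C@]2(O)C(C)(C)C[C@H](O)C[C@]2(C)O | intermediate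
14 | (4R,6R)-4-hydroxy-2,2,6-trimethylcyclohexan-1-one (actinol) | C[C@H]1C(=O)C(C)(C)C[C@H](O)C1 | starting material
15 | (4R,6R)-2,2,6-trimethyl-4-[(triethylsilyl)oxy]cyclohexan-1-one | C[C@H]1C(=O)C(C)(C)C[C@H](O[Si](CC)(CC)CC)C1 | intermediate
16 | (4R)-2,6,6-trimethyl-4-[(triethylsilyl)oxy]cyclohex-1-en-1-yl trifluoromethanesulfonate | CC1=C(OS(=O)(=O)C(F)(F)F)C(C)(C)C[C@H](O[Si](CC)(CC)CC)C1 | intermediate
17 | (E)-3-methylpent-2-en-4-yn-1-ol | C#C/C(C)=C/CO | starting material
18 | (2E)-3-methyl-5-[(4R)-2,6,6-trimethyl-4-[(triethylsilyl)oxy]cyclohex-1-en-1-yl]pent-2-en-4-yn-1-ol | CC1=C(C#C/C(C)=C/CO)C(C)(C)C[C@H](O[Si](CC)(CC)CC)C1 | intermediate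
19 | [(2E)-5-[(4R)-4-hydroxy-2,6,6-trimethylcyclohex-1-en-1-yl]-3-methylpent-2-en-4-yn-1-yl]triphenylphosphonium bromide | [Br-].CC1=C(C#C/C(C)=C/C[P+](c2ccccc2)(c2ccccc2)c2ccccc2)C(C)(C)C[C@H](O)C1 | intermediate
20 | (2E,4E,6E)-2,7-dimethylocta-2,4,6-trienedial | O=C/C(C)=C/C=C/C=C(C)/C=O | starting material
21 | (2E,4E,6E,8Z,10E)-13-[(4R)-4-hydroxy-2,6,6-trimethylcyclohex-1-en-1-yl]-2,7,11-trimethyltrideca-2,4,6,8,10-pentaen-12-ynal | CC1=C(C#C/C(C)=C/C=C\C(C)=C\C=C\C=C(C)\C=O)C(C)(C)C[C@H](O)C1 | intermediate (not isolated)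
22 | (2E,4E,6E,8E,10E)-13-[(4R)-4-hydroxy-2,6,6-trimethylcyclohex-1-en-1-yl]-2,7,11-trimethyltrideca-2,4,6,8,10-pentaen-12-ynal | CC1=C(C#C/C(C)=C/C=C/C(C)=C/C=C/C=C(C)/C=O)C(C)(C)C[C@H](O)C1 | intermediate
23 | (11Z)-isomer of the target | CC1=C(C#C/C(C)=C/C=C/C(C)=C/C=C/C=C(C)/C=C\C=C(C)\C=C\[C@]2(O)C(C)(C)C[C@H](O)C[C@]2(C)O)C(C)(C)C[C@H](O)C1 | intermediate (not isolated)
24 | all-E (3S,5S,6S,3'R)-7',8'-didehydro-5,6-dihydro-β,β-carotene-3,5,6,3'-tetrol | CC1=C(C#C/C(C)=C/C=C/C(C)=C/C=C/C=C(C)/C=C/C=C(C)/C=C/[C@]2(O)C(C)(C)C[C@H](O)C[C@]2(C)O)C(C)(C)C[C@H](O)C1 | target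

## Step count and risks

Total step count: 15. Longest linear sequence: 9 steps (steps 1, 3, 4, 5, 6, 7, 8, 9, 15).

The three steps most likely to fail:

1. Step 5 (key step). The tertiary radical may be quenched before it cyclises, the keto group may be hydrosilylated faster than it is attacked, or the alkoxy radical may fragment (β-scission of the bond to the oxygen-bearing neighbour, a 1,2-acyl shift) before it is reduced. The fallback sets out from 8 and comes back at 9. It runs the same ring closure as a halogen-abstraction chain without iron hydride or silane. Markovnikov hydrobromination of 8 (HBr, CH2Cl2, −40 °C) would give (4S,6R)-6-(2-bromo-2-methylpropyl)-4-hydroxy-4-methyloxane-2,3-dione F1. Slow addition of Bu3SnH with AIBN in benzene at 80 °C under high dilution would then generate the same tertiary radical by bromine abstraction, which adds 6-exo to the ketone; the O–H bond is made by hydrogen transfer from the stannane, and the tether controls the new centre as before.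

2. Step 3. The ester-conjugated azaenolate may be too weak a nucleophile for the epoxide (slow opening, proton transfer, self-condensation), and the facial control of the following hydroxylation rests on a flexible six-membered enolate. The fallback sets out from 3 and comes back at 8, so it replaces steps 3 and 4. The dianion of propanoic acid (2 LiN(i-Pr)2, THF) would open 3, and acid work-up would lactonise the product to (5R)-3-methyl-5-(2-methylprop-2-en-1-yl)oxolan-2-one F2. Enolate hydroxylation (LiN(i-Pr)2, then the same oxaziridine) anti to the side chain of the rigid five-membered ring would give (3S,5S)-3-hydroxy-3-methyl-5-(2-methylprop-2-en-1-yl)oxolan-2-one F3. Addition of PMBOCH2Li (from Bu3SnCH2OPMB and BuLi, −78 °C) to the lactone carbonyl would give (3S,5S)-3,5-dihydroxy-1-[(4-methoxyphenyl)methoxy]-3,7-dimethyloct-7-en-2-one F4. DDQ (CH2Cl2/H2O) would remove the PMB group to give (3S,5S)-1,3,5-trihydroxy-3,7-dimethyloct-7-en-2-one F5. TEMPO/PhI(OAc)2 would oxidise the primary alcohol and close the six-membered lactol to the lactone 8.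

3. Step 9. The pentadienyl cation is generated next to the tertiary 5,6-diol, so a semipinacol shift or dehydration may compete with capture by the phosphine, and the C9=C10 geometry may scramble. The fallback sets out from 11 and 22 and comes back at 24; it reverses the polarity of the last olefination so that no cation is formed beside the diol. Horner–Wadsworth–Emmons reaction of 11 with diethyl cyanomethylphosphonate (NaH, THF; the 9E isomer is separated) would give (2E,4E)-3-methyl-5-[(1S,2S,4S)-1,2,4-trihydroxy-2,6,6-trimethylcyclohexyl]penta-2,4-dienenitrile F6. Reduction with i-Bu2AlH and hydrolysis would give (2E,4E)-3-methyl-5-[(1S,2S,4S)-1,2,4-trihydroxy-2,6,6-trimethylcyclohexyl]penta-2,4-dienal F7. In parallel, 22 would be reduced (NaBH4, MeOH) to (2E,4E,6E,8E,10E)-13-[(4R)-4-hydroxy-2,6,6-trimethylcyclohex-1-en-1-yl]-2,7,11-trimethyltrideca-2,4,6,8,10-pentaen-12-yn-1-ol F8 and converted with PPh3·HBr into the corresponding [(2E,4E,6E,8E,10E)-13-[(4R)-4-hydroxy-2,6,6-trimethylcyclohex-1-en-1-yl]-2,7,11-trimethyltrideca-2,4,6,8,10-pentaen-12-yn-1-yl]triphenylphosphonium bromide F9. Wittig reaction of F7 with F9 (NaOMe, then thermal equilibration) would form C11=C12 and give 24.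

Further compounds

F1 | step 5 | (4S,6R)-6-(2-bromo-2-methylpropyl)-4-hydroxy-4-methyloxane-2,3-dione | O=C1O[C@@H](CC(C)(C)Br)C[C@](C)(O)C1=O
F2 | step 3 | (5R)-3-methyl-5-(2-methylprop-2-en-1-yl)oxolan-2-one (both C3 epimers) | O=C1O[C@@H](CC(C)=C)CC1C
F3 | step 3 | (3S,5S)-3-hydroxy-3-methyl-5-(2-methylprop-2-en-1-yl)oxolan-2-one | O=C1O[C@@H](CC(C)=C)C[C@]1(C)O
F4 | step 3 | (3S,5S)-3,5-dihydroxy-1-[(4-methoxyphenyl)methoxy]-3,7-dimethyloct-7-en-2-one | COc1ccc(COCC(=O)[C@@](C)(O)C[C@@H](O)CC(C)=C)cc1
F5 | step 3 | (3S,5S)-1,3,5-trihydroxy-3,7-dimethyloct-7-en-2-one | OCC(=O)[C@@](C)(O)C[C@@H](O)CC(C)=C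
F6 | step 9 | (2E,4E)-3-methyl-5-[(1S,2S,4S)-1,2,4-trihydroxy-2,6,6-trimethylcyclohexyl]penta-2,4-dienenitrile | N#C/C=C(C)/C=C/[C@]1(O)C(C)(C)C[C@H](O)C[C@]1(C)O
F7 | step 9 | (2E,4E)-3-methyl-5-[(1S,2S,4S)-1,2,4-trihydroxy-2,6,6-trimethylcyclohexyl]penta-2,4-dienal | O=C/C=C(C)/C=C/[C@]1(O)C(C)(C)C[C@H](O)C[C@]1(C)O
F8 | step 9 | (2E,4E,6E,8E,10E)-13-[(4R)-4-hydroxy-2,6,6-trimethylcyclohex-1-en-1-yl]-2,7,11-trimethyltrideca-2,4,6,8,10-pentaen-12-yn-1-ol | CC1=C(C#C/C(C)=C/C=C/C(C)=C/C=C/C=C(C)/CO)C(C)(C)C[C@H](O)C1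
F9 | step 9 | [(2E,4E,6E,8E,10E)-13-[(4R)-4-hydroxy-2,6,6-trimethylcyclohex-1-en-1-yl]-2,7,11-trimethyltrideca-2,4,6,8,10-pentaen-12-yn-1-yl]triphenylphosphonium bromide | [Br-].CC1=C(C#C/C(C)=C/C=C/C(C)=C/C=C/C=C(C)/C[P+](c2ccccc2)(c2ccccc2)c2ccccc2)C(C)(C)C[C@H](O)C1
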